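**Strategy**

Ring A (the cyclohexadienone) holds a quaternary carbon C4 that carries a methyl group and is bonded to the enol carbon C3, the neighbour of the acetyl-bearing C2: a ketone with an α-methyl quaternary carbon is the retron of alkene hydroacylation. The route rests on closing ring A at C3–C4 by an enantioselective carbene-catalysed intramolecular hydroacylation: an aldehyde carbon (future C3) adds to the internal carbon of a prenyl-bearing 1,1-disubstituted alkene, whose CH2 becomes the C4 methyl group. The precursor is a 3-methylisoxazole-4-carbaldehyde; its isoxazole masks the acetyl group and the C1 carbonyl. Unmasking and an aminomethyl-mediated methylene coupling with prenylated phloroacetophenone complete the target.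

Key step: step 8

Assumption: the target is treated as the tautomer drawn, in which the quaternary carbon is (R); the (5aS,10bR) triazolium salt is assumed to give this sense, and the temporary carbinol centre of 10–15 (erased in step 9) is drawn (R) as the assumed matched partner — if either sense proves opposite, the mirror-image triazolium salt (step 8) or oxazaborolidine (step 5) is used and nothing else changes.

**Route**

Step 1
Reactants: 1 2,3-dibromoprop-1-ene; 2 (2-methylprop-1-en-1-yl)magnesium bromide
Product: 3 2-bromo-5-methylhexa-1,4-diene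
Conditions: CuI (5 mol %), THF, −20 to 0 °C
Reagents that add atoms: none
Why: Copper-catalysed allylic substitution of the allylic bromide by the alkenyl Grignard reagent should leave the vinylic bromide untouched, and direct and allylic-shift attack give the same product.

Step 2
Reactants: 3 2-bromo-5-methylhexa-1,4-diene
Product: 5 5-methyl-2-methylidenehex-4-enal, via alkenyllithium 4 (not isolated)
Conditions: t-BuLi (2 equiv), Et2O, −78 °C; DMF, −78 to 0 °C; H2O
Reagents that add atoms: N,N-dimethylformamide, CN(C)C=O
Why: Bromine–lithium exchange followed by formylation of the alkenyllithium with DMF should give the α-substituted acrolein.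

Step 3
Reactants: 6 3,5-dimethyl-1,2-oxazole-4-carbonitrile; 5 5-methyl-2-methylidenehex-4-enal
Product: 8 racemic 5-(2-hydroxy-6-methyl-3-methylidenehept-5-en-1-yl)-3-methyl-1,2-oxazole-4-carbonitrile, via lithiated nitrile 7 (not isolated)
Conditions: LiN(i-Pr)2 (LDA), THF, −78 °C; then 5, −78 °C; AcOH quench at −78 °C
Reagents that add atoms: none
Why: Lateral (vinylogous) deprotonation of the 5-methyl group, which is activated through C5=C4 by the nitrile, and aldol-type 1,2-addition of the anion to the enal at low temperature should give the allylic alcohol.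

Step 4
Reactants: 8 racemic 5-(2-hydroxy-6-methyl-3-methylidenehept-5-en-1-yl)-3-methyl-1,2-oxazole-4-carbonitrile
Product: 9 3-methyl-5-(6-methyl-3-methylidene-2-oxohept-5-en-1-yl)-1,2-oxazole-4-carbonitrile
Conditions: Dess–Martin periodinane, CH2Cl2, 0 °C; used at once
Reagents that add atoms: none
Why: Dess–Martin oxidation of the allylic alcohol gives the enone under non-basic conditions, so the carbinol carbon can be reset enantioselectively.

Step 5
Reactants: 9 3-methyl-5-(6-methyl-3-methylidene-2-oxohept-5-en-1-yl)-1,2-oxazole-4-carbonitrile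
Product: 10 5-[(2R)-2-hydroxy-6-methyl-3-methylidenehept-5-en-1-yl]-3-methyl-1,2-oxazole-4-carbonitrile
Conditions: (S)-2-methyl-CBS-oxazaborolidine (0.2 equiv), catecholborane, toluene, −78 °C
Reagents that add atoms: none
Why: Corey–Bakshi–Shibata reduction should deliver hydride to one face of the enone, the branched alkenyl group acting as the large and the heteroarylmethyl group as the small substituent, to give the (R)-carbinol without touching the nitrile or the alkenes.

Step 6
Reactants: 10 5-[(2R)-2-hydroxy-6-methyl-3-methylidenehept-5-en-1-yl]-3-methyl-1,2-oxazole-4-carbonitrile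
Product: 11 5-[(2R)-2-[tert-butyl(dimethyl)silyl]oxy-6-methyl-3-methylidenehept-5-en-1-yl]-3-methyl-1,2-oxazole-4-carbonitrile
Conditions: TBSOTf, 2,6-lutidine, CH2Cl2, −78 to 0 °C
Reagents that add atoms: tert-butyldimethylsilyl trifluoromethanesulfonate, CC(C)(C)[Si](C)(C)OS(=O)(=O)C(F)(F)F
Why: Silylation blocks the hydroxyl group, which would otherwise close a lactol onto the aldehyde made in the next step.

Step 7
Reactants: 11 5-[(2R)-2-[tert-butyl(dimethyl)silyl]oxy-6-methyl-3-methylidenehept-5-en-1-yl]-3-methyl-1,2-oxazole-4-carbonitrile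
Product: 13 5-[(2R)-2-[tert-butyl(dimethyl)silyl]oxy-6-methyl-3-methylidenehept-5-en-1-yl]-3-methyl-1,2-oxazole-4-carbaldehyde, via aldimine 12 (not isolated)
Conditions: i-Bu2AlH (DIBAL-H), toluene, −78 °C; then aq. potassium sodium tartrate, wet silica gel
Reagents that add atoms: water, O
Why: Partial reduction of the nitrile stops at the aluminium aldimine, which hydrolyses to the aldehyde on work-up, while the silyl ether, both alkenes and the isoxazole should not react at −78 °C.

Step 8
Reactants: 13 5-[(2R)-2-[tert-butyl(dimethyl)silyl]oxy-6-methyl-3-methylidenehept-5-en-1-yl]-3-methyl-1,2-oxazole-4-carbaldehyde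
Product: 14 (5R,6R)-6-[tert-butyl(dimethyl)silyl]oxy-3,5-dimethyl-5-(3-methylbut-2-en-1-yl)-6,7-dihydro-1,2-benzoxazol-4(5H)-one
Conditions: (5aS,10bR)-2-mesityl-5a,10b-dihydro-4H,6H-indeno[2,1-b][1,2,4]triazolo[4,3-d][1,4]oxazin-2-ium chloride (20 mol %), DBU (20 mol %), 1,4-dioxane, 90 °C; chromatographic removal of any C5 epimer
Reagents that add atoms: none
Why: The triazolylidene freed by DBU adds to the aldehyde carbon of 13 to give an enaminol, whose nucleophilic carbon bonds to the internal carbon of the 1,1-disubstituted alkene while its O–H hydrogen passes to the terminal CH2 in one concerted, asynchronous ene-type event (Conia-ene-like), and loss of the carbene gives the ketone. The closest known reaction type is the carbene-catalysed intramolecular hydroacylation of unactivated alkenes, which converts aryl aldehydes with an ortho-tethered 1,1-disubstituted alkene into six-membered ketones with an α-methyl quaternary carbon, also enantioselectively with chiral triazolium salts. The new carbocycle (future ring A) closes 6-exo-trig, the alkene CH2 ending outside the ring as the methyl group. The quaternary centre is set by the chiral carbene, which shields one face of the alkene in the hydrogen-transfer transition state; the adjacent (R)-silyloxy centre is the matched partner and turns any minor isomer into a separable diastereomer. The step needs the disubstituted alkene to react in preference to the prenyl alkene and C–C bonding at its internal carbon: the tether length allows only this six-membered closure, trisubstituted alkenes are inert to this catalysis, the substrate holds no Michael acceptor for a competing Stetter reaction, and the 3-methyl group keeps the isoxazole stable to DBU.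

Step 9
Reactants: 14 (5R,6R)-6-[tert-butyl(dimethyl)silyl]oxy-3,5-dimethyl-5-(3-methylbut-2-en-1-yl)-6,7-dihydro-1,2-benzoxazol-4(5H)-one
Product: 16 (5R)-3,5-dimethyl-5-(3-methylbut-2-en-1-yl)-1,2-benzoxazole-4,6(5H,7H)-dione, via hydroxy ketone 15 (not isolated)
Conditions: Bu4NF, AcOH, THF, 0 °C to rt; then Dess–Martin periodinane, CH2Cl2, rt
Reagents that add atoms: none
Why: Buffered fluoride desilylation avoids retro-aldol opening of the β-hydroxy ketone, and Dess–Martin oxidation then gives the 1,3-diketone and erases the temporary carbinol centre, leaving the quaternary carbon (no α-hydrogen) as the only stereocentre.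

Step 10
Reactants: 16 (5R)-3,5-dimethyl-5-(3-methylbut-2-en-1-yl)-1,2-benzoxazole-4,6(5H,7H)-dione
Product: 18 (4R)-2-acetyl-3,5-dihydroxy-4-methyl-4-(3-methylbut-2-en-1-yl)cyclohexa-2,5-dien-1-one, via enaminone 17 (not isolated)
Conditions: Mo(CO)6, MeCN/H2O, 80 °C; then 2 M aq. NaOH, EtOH, 60 °C; 1 M HCl, 0 °C
Reagents that add atoms: water, O
Why: Reductive N–O cleavage of the isoxazole unveils the vinylogous amide, and alkaline hydrolysis releases the 2-acetyl-1,3-dione, the triketone being shielded from retro-Claisen cleavage as its delocalised anion and the prenyl alkene being inert to both stages.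

Step 11
Reactants: 19 1-(2,4,6-trihydroxyphenyl)ethan-1-one; 20 1-bromo-3-methylbut-2-ene
Product: 21 1-[2,4,6-trihydroxy-3-(3-methylbut-2-en-1-yl)phenyl]ethan-1-one
Conditions: DBU, THF, 0 °C to rt
Reagents that add atoms: none
Why: C-alkylation of the phloroglucinol phenoxide with prenyl bromide, run with limiting bromide to favour the mono-prenyl product.

Step 12
Reactants: 21 1-[2,4,6-trihydroxy-3-(3-methylbut-2-en-1-yl)phenyl]ethan-1-one
Product: 22 1-[3-[(dimethylamino)methyl]-2,4,6-trihydroxy-5-(3-methylbut-2-en-1-yl)phenyl]ethan-1-one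
Conditions: 37% aq. HCHO, 40% aq. Me2NH, EtOH, 0 °C to rt
Reagents that add atoms: formaldehyde, C=O; dimethylamine, CNC
Why: Mannich reaction at the only free position of the electron-rich ring installs the future bridge carbon with a leaving group.

Step 13
Reactants: 18 (4R)-2-acetyl-3,5-dihydroxy-4-methyl-4-(3-methylbut-2-en-1-yl)cyclohexa-2,5-dien-1-one; 22 1-[3-[(dimethylamino)methyl]-2,4,6-trihydroxy-5-(3-methylbut-2-en-1-yl)phenyl]ethan-1-one
Product: 23 (4R)-2-acetyl-6-[[3-acetyl-2,4,6-trihydroxy-5-(3-methylbut-2-en-1-yl)phenyl]methyl]-3,5-dihydroxy-4-methyl-4-(3-methylbut-2-en-1-yl)cyclohexa-2,5-dien-1-one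
Conditions: 1,4-dioxane, 80 °C
Reagents that add atoms: none
Why: The acidic triketone protonates the Mannich base, thermal loss of dimethylamine gives an ortho-quinone methide, and Michael addition of the only free enol carbon (C6) of 18 forms the methylene bridge without touching the quaternary centre.

**Compound list**

1 | 2,3-dibromoprop-1-ene | C=C(Br)CBr | starting material
2 | (2-methylprop-1-en-1-yl)magnesium bromide | CC(C)=C[Mg]Br | starting material
3 | 2-bromo-5-methylhexa-1,4-diene | C=C(Br)CC=C(C)C | intermediate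
4 | (5-methylhexa-1,4-dien-2-yl)lithium (not isolated) | [Li]C(=C)CC=C(C)C | intermediate
5 | 5-methyl-2-methylidenehex-4-enal | C=C(CC=C(C)C)C=O | intermediate
6 | 3,5-dimethyl-1,2-oxazole-4-carbonitrile | Cc1noc(C)c1C#N | starting material
7 | [(4-cyano-3-methyl-1,2-oxazol-5-yl)methyl]lithium (not isolated) | [Li]Cc1onc(C)c1C#N | intermediate
8 | racemic 5-(2-hydroxy-6-methyl-3-methylidenehept-5-en-1-yl)-3-methyl-1,2-oxazole-4-carbonitrile | Cc1noc(CC(O)C(=C)CC=C(C)C)c1C#N | intermediate
9 | 3-methyl-5-(6-methyl-3-methylidene-2-oxohept-5-en-1-yl)-1,2-oxazole-4-carbonitrile | Cc1noc(CC(=O)C(=C)CC=C(C)C)c1C#N | intermediate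
10 | 5-[(2R)-2-hydroxy-6-methyl-3-methylidenehept-5-en-1-yl]-3-methyl-1,2-oxazole-4-carbonitrile | Cc1noc(C[C@@H](O)C(=C)CC=C(C)C)c1C#N | intermediate
11 | 5-[(2R)-2-[tert-butyl(dimethyl)silyl]oxy-6-methyl-3-methylidenehept-5-en-1-yl]-3-methyl-1,2-oxazole-4-carbonitrile | Cc1noc(C[C@@H](O[Si](C)(C)C(C)(C)C)C(=C)CC=C(C)C)c1C#N | intermediate
12 | N-unsubstituted aldimine of aldehyde 13 (not isolated) | Cc1noc(C[C@@H](O[Si](C)(C)C(C)(C)C)C(=C)CC=C(C)C)c1C=N | intermediate
13 | 5-[(2R)-2-[tert-butyl(dimethyl)silyl]oxy-6-methyl-3-methylidenehept-5-en-1-yl]-3-methyl-1,2-oxazole-4-carbaldehyde | Cc1noc(C[C@@H](O[Si](C)(C)C(C)(C)C)C(=C)CC=C(C)C)c1C=O | intermediate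
14 | (5R,6R)-6-[tert-butyl(dimethyl)silyl]oxy-3,5-dimethyl-5-(3-methylbut-2-en-1-yl)-6,7-dihydro-1,2-benzoxazol-4(5H)-one | Cc1noc2c1C(=O)[C@](C)(CC=C(C)C)[C@H](O[Si](C)(C)C(C)(C)C)C2 | intermediate
15 | (5R,6R)-6-hydroxy-3,5-dimethyl-5-(3-methylbut-2-en-1-yl)-6,7-dihydro-1,2-benzoxazol-4(5H)-one (not isolated) | Cc1noc2c1C(=O)[C@](C)(CC=C(C)C)[C@H](O)C2 | intermediate
16 | (5R)-3,5-dimethyl-5-(3-methylbut-2-en-1-yl)-1,2-benzoxazole-4,6(5H,7H)-dione | Cc1noc2c1C(=O)[C@](C)(CC=C(C)C)C(=O)C2 | intermediate
17 | (4R)-2-(1-aminoethylidene)-4-methyl-4-(3-methylbut-2-en-1-yl)cyclohexane-1,3,5-trione (not isolated) | CC(N)=C1C(=O)[C@](C)(CC=C(C)C)C(=O)CC1=O | intermediate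
18 | (4R)-2-acetyl-3,5-dihydroxy-4-methyl-4-(3-methylbut-2-en-1-yl)cyclohexa-2,5-dien-1-one | CC(=O)C1=C(O)[C@](C)(CC=C(C)C)C(O)=CC1=O | intermediate
19 | 1-(2,4,6-trihydroxyphenyl)ethan-1-one | CC(=O)c1c(O)cc(O)cc1O | starting material
20 | 1-bromo-3-methylbut-2-ene | CC(C)=CCBr | starting material
21 | 1-[2,4,6-trihydroxy-3-(3-methylbut-2-en-1-yl)phenyl]ethan-1-one | CC(=O)c1c(O)c(CC=C(C)C)c(O)cc1O | intermediate
22 | 1-[3-[(dimethylamino)methyl]-2,4,6-trihydroxy-5-(3-methylbut-2-en-1-yl)phenyl]ethan-1-one | CC(=O)c1c(O)c(CC=C(C)C)c(O)c(CN(C)C)c1O | intermediate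
23 | (4R)-2-acetyl-6-[[3-acetyl-2,4,6-trihydroxy-5-(3-methylbut-2-en-1-yl)phenyl]methyl]-3,5-dihydroxy-4-methyl-4-(3-methylbut-2-en-1-yl)cyclohexa-2,5-dien-1-one | CC(=O)C1=C(O)[C@](C)(CC=C(C)C)C(O)=C(Cc2c(O)c(CC=C(C)C)c(O)c(C(C)=O)c2O)C1=O | target

Total step count: 13. Longest linear sequence: 11 steps (steps 1 to 10, then step 13).

**Steps most likely to fail**

Step 8. The ene-type hydrogen transfer to an alkyl-substituted alkene next to a silyloxy-bearing carbon may be too slow, so that benzoin dimerisation or base-induced β-elimination of silanolate outruns the ring closure, or the facial selectivity may be poor. The fallback closes the same C–C bond by a radical route and sets out from nitrile 11. Fe(acac)3 and PhSiH3 in EtOH at 60 °C transfer a hydrogen atom to the CH2 of the 1,1-disubstituted alkene (Mukaiyama-type hydrogen-atom-transfer radical cyclisation). The tertiary radical adds 6-exo-dig to the nitrile carbon, and the iminyl radical is reduced to the cyclic ketimine (5S,6R)-6-[tert-butyl(dimethyl)silyl]oxy-3,5-dimethyl-5-(3-methylbut-2-en-1-yl)-6,7-dihydro-1,2-benzoxazol-4(5H)-imine F1 (same spatial arrangement as 14; the descriptor changes by the priority rules only). Aqueous acetic acid hydrolyses it to the ketone. Facial control would here come from the silyloxy centre alone, and the C5 epimer (5S,6R)-6-[tert-butyl(dimethyl)silyl]oxy-3,5-dimethyl-5-(3-methylbut-2-en-1-yl)-6,7-dihydro-1,2-benzoxazol-4(5H)-one F2 would be removed by chromatography. The fallback comes back to the route at 14.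

Step 10. Hydrolysis of the hydrogen-bonded vinylogous amide may stall, or forcing alkali may start retro-Claisen loss of the acetyl group. The fallback sets out from enaminone 17, isolated after the Mo(CO)6 stage. Boc2O and DMAP in MeCN convert it into the N-acylated vinylogous imide tert-butyl N-[1-[(3R)-3-methyl-3-(3-methylbut-2-en-1-yl)-2,4,6-trioxocyclohexylidene]ethyl]carbamate F3. Its activated C–N bond is then cleaved by LiOH in THF/H2O at 0 °C (any enol carbonate formed is cleaved in the same operation). The fallback comes back to the route at 18.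

Step 13. The quinone methide may be captured by phenolic material to give the ring-B homodimer, O-alkylation may compete, or retro-Mannich exchange may scramble the bridge. The fallback builds the bridge by reductive alkylation and sets out from 19. Vilsmeier–Haack formylation (POCl3, DMF, EtOAc, 0 °C to rt) gives 3-acetyl-2,4,6-trihydroxybenzaldehyde F4. C-prenylation with 20 (DBU, THF) gives 3-acetyl-2,4,6-trihydroxy-5-(3-methylbut-2-en-1-yl)benzaldehyde F5. Three-component reductive alkylation with 18 (L-proline cat., diethyl 2,6-dimethyl-1,4-dihydropyridine-3,5-dicarboxylate, CH2Cl2, rt) then proceeds through the Knoevenagel adduct (4S)-2-acetyl-6-[[3-acetyl-2,4,6-trihydroxy-5-(3-methylbut-2-en-1-yl)phenyl]methylidene]-3-hydroxy-4-methyl-4-(3-methylbut-2-en-1-yl)cyclohex-2-ene-1,5-dione F6 (not isolated; same spatial arrangement as 18), which is reduced in the flask by hydride transfer. The fallback comes back to the route at 23.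

Further compounds
F1 | step 8 | (5S,6R)-6-[tert-butyl(dimethyl)silyl]oxy-3,5-dimethyl-5-(3-methylbut-2-en-1-yl)-6,7-dihydro-1,2-benzoxazol-4(5H)-imine | Cc1noc2c1C(=N)[C@](C)(CC=C(C)C)[C@H](O[Si](C)(C)C(C)(C)C)C2
F2 | step 8 | (5S,6R)-6-[tert-butyl(dimethyl)silyl]oxy-3,5-dimethyl-5-(3-methylbut-2-en-1-yl)-6,7-dihydro-1,2-benzoxazol-4(5H)-one | Cc1noc2c1C(=O)[C@@](C)(CC=C(C)C)[C@H](O[Si](C)(C)C(C)(C)C)C2
F3 | step 10 | tert-butyl N-[1-[(3R)-3-methyl-3-(3-methylbut-2-en-1-yl)-2,4,6-trioxocyclohexylidene]ethyl]carbamate | CC(NC(=O)OC(C)(C)C)=C1C(=O)[C@](C)(CC=C(C)C)C(=O)CC1=O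
F4 | step 13 | 3-acetyl-2,4,6-trihydroxybenzaldehyde | CC(=O)c1c(O)cc(O)c(C=O)c1O
F5 | step 13 | 3-acetyl-2,4,6-trihydroxy-5-(3-methylbut-2-en-1-yl)benzaldehyde | CC(=O)c1c(O)c(CC=C(C)C)c(O)c(C=O)c1O
F6 | step 13 | (4S)-2-acetyl-6-[[3-acetyl-2,4,6-trihydroxy-5-(3-methylbut-2-en-1-yl)phenyl]methylidene]-3-hydroxy-4-methyl-4-(3-methylbut-2-en-1-yl)cyclohex-2-ene-1,5-dione | CC(=O)C1=C(O)[C@](C)(CC=C(C)C)C(=O)C(=Cc2c(O)c(CC=C(C)C)c(O)c(C(C)=O)c2O)C1=O
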